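**Strategy.** Ring B is disconnected at C6–C7 and C9–C10 (labdane numbering). An open-chain methyl ketone that already carries the side chain acts as an acetone-type α,α'-bis-nucleophile (C7 and C9) towards a ring A building block that offers an aldehyde (C6) and a latent tertiary cation (C10). In one flask a Mukaiyama aldol addition makes C6–C7, and the enol of the new ketone then captures the C10 cation, closing ring B as a trans-decalin with the C6 hydroxyl in place. The step exploits the 1,3-oxygenation pattern C6–C7–C8 of ring B next to the quaternary C10. The precursors are a Diels–Alder-derived cyclohexenyl aldehyde and a silyl enol ether.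

Key step: step 7

Assumptions: (a) Bicyclic compounds carry labdane locants: ring A = C1–C5 and C10; ring B = C5–C10; C18 = ester carbon on C4; C20 = methyl on C10; C17 = carbon on C8; side chain C11–C16 from C9. (b) The facial sense of the chiral catalysts in steps 2 and 13 is assigned by analogy; if it proves opposite, the antipodal catalyst or ligand is used with no other change.

Step 1
Reactants: 1 2,2-dimethoxyacetaldehyde; 2 methyl 2-(triphenylphosphoranylidene)propanoate
Product: 4 methyl (2E)-2-methyl-4-oxobut-2-enoate, via dimethyl acetal ester 3 (not isolated)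
Conditions: CH2Cl2, 25 °C; then 1 M HCl, THF, 25 °C
Reagents that add atoms: water, O
Why: Wittig olefination with a stabilized α-methyl ylide is E-selective, and the conjugated dimethyl acetal is hydrolysed by dilute acid without moving the double bond.

Step 2
Reactants: 4 methyl (2E)-2-methyl-4-oxobut-2-enoate; 5 (3E)-penta-1,3-diene
Product: 6 methyl (1R,2R,3R)-2-formyl-1,3-dimethylcyclohex-4-ene-1-carboxylate
Conditions: (S)-1-(2-methylphenyl)-3,3-diphenyltetrahydro-1H,3H-pyrrolo[1,2-c][1,3,2]oxazaborole (20 mol %) activated with HN(SO2CF3)2 (20 mol %), CH2Cl2, −78 to −40 °C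
Reagents that add atoms: none
Why: Catalytic enantioselective Diels–Alder reaction in which the Lewis-acid-bound formyl group directs ortho regiochemistry and endo approach (formyl cis to the C3 methyl), the E-dienophile places formyl trans to the ester, and the catalyst face sets the absolute configuration of C1 and C2 (labdane C4 and C5).

Step 3
Reactants: 6 methyl (1R,2R,3R)-2-formyl-1,3-dimethylcyclohex-4-ene-1-carboxylate
Product: 7 methyl (1R,2R)-2-formyl-1,3-dimethylcyclohex-3-ene-1-carboxylate
Conditions: [Pd(μ-Br)(P(t-Bu)3)]2 (1 mol %), toluene, 40 °C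
Reagents that add atoms: none
Why: Palladium-hydride alkene isomerization (insertion and β-hydride elimination) should move the disubstituted double bond to the trisubstituted C3=C4 position and stop there, because a further shift into conjugation would need a tertiary alkylpalladium at C3; C1 and C2 are not touched under these neutral conditions.

Step 4
Reactants: 8 methyl acetoacetate
Product: 9 methyl (2E)-3-{[(trifluoromethyl)sulfonyl]oxy}but-2-enoate
Conditions: (CF3SO2)2O, aqueous (CH3)4NOH, hexanes, 0 °C
Reagents that add atoms: trifluoromethanesulfonic anhydride, O=S(=O)(OS(=O)(=O)C(F)(F)F)C(F)(F)F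
Why: O-Triflation of the non-chelated tetramethylammonium enolate of the β-keto ester places the triflate trans to the ester (E), whereas a chelated lithium enolate would give the Z isomer.

Step 5
Reactants: 10 2-(3-chloropropyl)-2-methyl-1,3-dioxolane; 9 methyl (2E)-3-{[(trifluoromethyl)sulfonyl]oxy}but-2-enoate
Product: 13 methyl (2E)-3-methyl-7-oxooct-2-enoate, via Grignard reagent 11 (not isolated), via ketal ester 12 (not isolated)
Conditions: 10, Mg, THF, 50 °C; then 9, Fe(acac)3 (5 mol %), THF, −30 °C; then 1 M HCl, acetone, 25 °C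
Reagents that add atoms: water, O
Why: Iron-catalysed Kumada-type cross-coupling of an alkyl Grignard reagent with an enol triflate proceeds with retention of alkene geometry and faster than attack on the ester, and dilute acid then unmasks the ketone.

Step 6
Reactants: 13 methyl (2E)-3-methyl-7-oxooct-2-enoate
Product: 14 methyl (2E)-3-methyl-7-[(trimethylsilyl)oxy]octa-2,7-dienoate
Conditions: LiN(i-Pr)2, (CH3)3SiCl (internal quench), THF, −78 °C
Reagents that add atoms: chlorotrimethylsilane, C[Si](C)(C)Cl
Why: Kinetic deprotonation of the methyl ketone at its methyl group with in situ silylation gives the less substituted silyl enol ether before the enolate can equilibrate or add to the enoate.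

Step 7
Reactants: 7 methyl (1R,2R)-2-formyl-1,3-dimethylcyclohex-3-ene-1-carboxylate; 14 methyl (2E)-3-methyl-7-[(trimethylsilyl)oxy]octa-2,7-dienoate
Product: 16 methyl (4R,5R,6S,9R,10S)-6-hydroxy-9-[(3E)-5-methoxy-3-methyl-5-oxopent-3-en-1-yl]-4,10-dimethyl-8-oxo-trans-decalin-4-carboxylate (labdane locants), via aldol adduct 15 (not isolated)
Conditions: TiCl4 (1.1 equiv), CH2Cl2, −78 °C; then CF3SO3H (1.5 equiv), −78 to −30 °C; aqueous NaHCO3
Reagents that add atoms: none
Why: Proposed new method: TiCl4 binds the aldehyde and the C4 ester carbonyl of 7 in a chelate, C7 of silyl enol ether 14 adds to C6 (Mukaiyama aldol), and CF3SO3H then protonates C1 of the ring alkene so that the tertiary C10 cation is captured by C9 of the enol of the new ketone. The closest known reaction type is the cation–olefin cyclization terminated by the enol of a β-keto ester; the one-flask tandem with an aldol step and a simple ketone enol is not established. Ring B closes in a 6-(enolendo) mode through a chair transition state. C6 (S) is set by the chelate (attack on the formyl face syn to H5), C10 (S) by attack of C9 cis to H5 and away from the axial C4 methyl, which gives the trans ring fusion, and C9 (R) by equilibration through the enol to the equatorial side chain. The step needs C- over O-alkylation (O-attack gives a cyclic oxocarbenium ion that reopens under the acid, and closure through C7 would give a four-membered ring), aldol addition before ionization (secured by adding the Brønsted acid last) and survival of the β-hydroxy ketone (the homoallylic C6 hydroxyl cannot ionize to a stabilized cation and, once ring B is closed, its equatorial C–O bond is poorly aligned for elimination).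

Step 8
Reactants: 16 bicyclic hydroxy ketone
Product: 17 methyl (4R,5R,6S,9S,10R)-6-hydroxy-9-[(3E)-5-methoxy-3-methyl-5-oxopent-3-en-1-yl]-4,10-dimethyl-8-methylidene-trans-decalin-4-carboxylate (labdane locants)
Conditions: Zn, CH2Br2, TiCl4, THF/CH2Cl2, 0 to 25 °C
Reagents that add atoms: dibromomethane, BrCBr
Why: Takai–Lombardo methylenation converts the hindered, enolizable ketone into the exocyclic alkene without base, so both esters, the free hydroxyl and the C9 configuration should survive.

Step 9
Reactants: 17 exocyclic alkene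
Product: 18 methyl (4R,5R,6S,8R,9R,10S)-6,8-dihydroxy-9-[(3E)-5-methoxy-3-methyl-5-oxopent-3-en-1-yl]-4,8,10-trimethyl-trans-decalin-4-carboxylate (labdane locants)
Conditions: Co(acac)2 (20 mol %), PhSiH3, O2 (1 atm), THF, 25 °C
Reagents that add atoms: dioxygen, O=O
Why: Mukaiyama hydration (hydrogen-atom transfer from a cobalt hydride, trapping of the tertiary C8 radical by O2, reduction of the peroxide) is Markovnikov-selective for the electron-rich 1,1-disubstituted alkene over the enoate, and O2 should enter from the equatorial α-face because the β-face is blocked by the axial C10 methyl, giving the 8α-hydroxy-8β-methyl centre.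

Step 10
Reactants: 18 diol enoate
Product: 19 methyl (4R,5R,6S,8R,9R,10S)-6,8-dihydroxy-9-[(3E)-5-hydroxy-3-methylpent-3-en-1-yl]-4,8,10-trimethyl-trans-decalin-4-carboxylate (labdane locants)
Conditions: i-Bu2AlH (5 equiv), CH2Cl2, −78 °C; aqueous potassium sodium tartrate
Reagents that add atoms: none
Why: i-Bu2AlH reduces the unhindered conjugated ester to the allylic alcohol at low temperature, while the C4 ester, shielded by its quaternary centre, should survive.

Step 11
Reactants: 19 allylic alcohol
Product: 20 methyl (4R,5R,6S,8R,9R,10S)-6,8-dihydroxy-4,8,10-trimethyl-9-[(3E)-3-methyl-5-oxopent-3-en-1-yl]-trans-decalin-4-carboxylate (labdane locants)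
Conditions: MnO2 (activated), CH2Cl2, 25 °C
Reagents that add atoms: none
Why: MnO2 oxidizes only the allylic primary alcohol; the secondary C6 and tertiary C8 hydroxyls are inert.

Step 12
Reactants: 21 4-methylfuran-2(5H)-one
Product: 22 4-methyl-2-[(trimethylsilyl)oxy]furan
Conditions: (CH3)3SiOSO2CF3, Et3N, CH2Cl2, 0 °C
Reagents that add atoms: trimethylsilyl trifluoromethanesulfonate, C[Si](C)(C)OS(=O)(=O)C(F)(F)F
Why: Soft enolization and O-silylation of the butenolide give the aromatic 2-silyloxyfuran.

Step 13
Reactants: 20 enal; 22 4-methyl-2-[(trimethylsilyl)oxy]furan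
Product: 24 CNP0104474.1, methyl (4R,5R,6S,8R,9R,10S)-6,8-dihydroxy-9-{(3E,5S)-5-hydroxy-3-methyl-5-[(2S)-3-methyl-5-oxo-2,5-dihydrofuran-2-yl]pent-3-en-1-yl}-4,8,10-trimethyl-trans-decalin-4-carboxylate (labdane locants), via silyl ether 23 (not isolated)
Conditions: Ti(O-i-Pr)4 (20 mol %), (R)-1,1'-bi-2-naphthol (20 mol %), Et2O, −20 °C; then 1 M HCl, THF, 0 °C
Reagents that add atoms: none
Why: Catalytic asymmetric vinylogous Mukaiyama aldol reaction in which the furan attacks through C5 in an open transition state that favours the like (threo) adduct and the chiral titanium binaphtholate selects the aldehyde face, setting C15 (S) and C16 (S); acid work-up removes the silyl group.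

**Compound list**

1 | 2,2-dimethoxyacetaldehyde | COC(OC)C=O | starting material
2 | methyl 2-(triphenylphosphoranylidene)propanoate | COC(=O)C(C)=P(c1ccccc1)(c1ccccc1)c1ccccc1 | starting material
3 | methyl (2E)-4,4-dimethoxy-2-methylbut-2-enoate | COC(OC)/C=C(\C)C(=O)OC | intermediate (not isolated)
4 | methyl (2E)-2-methyl-4-oxobut-2-enoate | O=C/C=C(\C)C(=O)OC | intermediate
5 | (3E)-penta-1,3-diene | C=C/C=C/C | starting material
6 | methyl (1R,2R,3R)-2-formyl-1,3-dimethylcyclohex-4-ene-1-carboxylate | COC(=O)[C@]1(C)CC=C[C@@H](C)[C@H]1C=O | intermediate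
7 | methyl (1R,2R)-2-formyl-1,3-dimethylcyclohex-3-ene-1-carboxylate | COC(=O)[C@]1(C)CCC=C(C)[C@H]1C=O | intermediate
8 | methyl acetoacetate | COC(=O)CC(C)=O | starting material
9 | methyl (2E)-3-{[(trifluoromethyl)sulfonyl]oxy}but-2-enoate | COC(=O)/C=C(\C)OS(=O)(=O)C(F)(F)F | intermediate
10 | 2-(3-chloropropyl)-2-methyl-1,3-dioxolane | CC1(CCCCl)OCCO1 | starting material
11 | [3-(2-methyl-1,3-dioxolan-2-yl)propyl]magnesium chloride | CC1(CCC[Mg]Cl)OCCO1 | intermediate (not isolated)
12 | methyl (2E)-3-methyl-6-(2-methyl-1,3-dioxolan-2-yl)hex-2-enoate | COC(=O)/C=C(\C)CCCC1(C)OCCO1 | intermediate (not isolated)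
13 | methyl (2E)-3-methyl-7-oxooct-2-enoate | COC(=O)/C=C(\C)CCCC(C)=O | intermediate
14 | methyl (2E)-3-methyl-7-[(trimethylsilyl)oxy]octa-2,7-dienoate | COC(=O)/C=C(\C)CCCC(=C)O[Si](C)(C)C | intermediate
15 | methyl (1R,2R)-2-[(1S,7E)-1-hydroxy-9-methoxy-7-methyl-3,9-dioxonon-7-en-1-yl]-1,3-dimethylcyclohex-3-ene-1-carboxylate | COC(=O)[C@]1(C)CCC=C(C)[C@H]1[C@@H](O)CC(=O)CCC/C(C)=C/C(=O)OC | intermediate (not isolated)
16 | bicyclic hydroxy ketone (4R,5R,6S,9R,10S; 6-hydroxy, 8-oxo, enoate side chain on C9) | COC(=O)[C@]1(C)CCC[C@@]2(C)[C@H]1[C@@H](O)CC(=O)[C@@H]2CC/C(C)=C/C(=O)OC | intermediate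
17 | 8-methylidene compound (4R,5R,6S,9S,10R) | COC(=O)[C@]1(C)CCC[C@@]2(C)[C@H]1[C@@H](O)CC(=C)[C@@H]2CC/C(C)=C/C(=O)OC | intermediate
18 | 6,8-diol enoate (4R,5R,6S,8R,9R,10S) | COC(=O)[C@]1(C)CCC[C@@]2(C)[C@H]1[C@@H](O)C[C@@](C)(O)[C@@H]2CC/C(C)=C/C(=O)OC | intermediate
19 | 6,8-diol allylic alcohol (4R,5R,6S,8R,9R,10S) | COC(=O)[C@]1(C)CCC[C@@]2(C)[C@H]1[C@@H](O)C[C@@](C)(O)[C@@H]2CC/C(C)=C/CO | intermediate
20 | 6,8-diol enal (4R,5R,6S,8R,9R,10S) | COC(=O)[C@]1(C)CCC[C@@]2(C)[C@H]1[C@@H](O)C[C@@](C)(O)[C@@H]2CC/C(C)=C/C=O | intermediate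
21 | 4-methylfuran-2(5H)-one | CC1=CC(=O)OC1 | starting material
22 | 4-methyl-2-[(trimethylsilyl)oxy]furan | Cc1coc(O[Si](C)(C)C)c1 | intermediate
23 | 15-O-trimethylsilyl ether of 24 | COC(=O)[C@]1(C)CCC[C@@]2(C)[C@H]1[C@@H](O)C[C@@](C)(O)[C@@H]2CC/C(C)=C/[C@H](O[Si](C)(C)C)[C@H]1OC(=O)C=C1C | intermediate (not isolated)
24 | CNP0104474.1 (4R,5R,6S,8R,9R,10S,13E,15S,16S) | COC(=O)[C@]1(C)CCC[C@@]2(C)[C@H]1[C@@H](O)C[C@@](C)(O)[C@@H]2CC/C(C)=C/[C@H](O)[C@H]1OC(=O)C=C1C | target

**Total step count:** 13.
**Longest linear sequence:** 9 steps (steps 4, 5, 6, 7, 8, 9, 10, 11, 13; the branch through steps 1, 2, 3 is equally long).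

**Steps most likely to fail**

1. Step 7 (proposed new method). What may go wrong: elimination of the aldol hydroxyl before ring closure, capture of the C10 cation by the ketone or ester oxygen instead of by C9, loss of the C5 configuration through proton loss from the C10 cation, or poor facial control at C6.

2. Step 3. What may go wrong: double-bond migration running on into conjugation with the formyl group, with loss of the C2 stereocentre, or incomplete migration. Fallback (sets out from 6, returns at 7): the formyl group is masked first. Acetalization (ethane-1,2-diol, pyridinium 4-toluenesulfonate, benzene, water removal) gives methyl (1R,2R,3R)-2-(1,3-dioxolan-2-yl)-1,3-dimethylcyclohex-4-ene-1-carboxylate F1, which has neither an acidic C2–H nor a conjugative sink. Alkene migration (RhCl3·3H2O, ethanol, 60 °C) should then stop at the trisubstituted alkene, methyl (1R,2R)-2-(1,3-dioxolan-2-yl)-1,3-dimethylcyclohex-3-ene-1-carboxylate F2, and dilute aqueous HCl in acetone at 0 °C releases 7.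

3. Step 13. What may go wrong: poor facial and like/unlike selectivity in a C–C bond formation remote from all existing stereocentres, and interference of the free hydroxyls with the titanium catalyst. Fallback (sets out from 20, returns at 24): the like/unlike problem is separated from the facial problem. The addition of 22 to 20 is run with a chiral Lewis acid that favours the unlike (erythro) adduct with the correct C16 configuration, the (15R,16S) diastereomer F3. Mitsunobu inversion of its allylic C15 carbinol (4-nitrobenzoic acid, PPh3, diisopropyl azodicarboxylate, THF, 0 °C; the hindered C6 and tertiary C8 hydroxyls should not react) gives the (15S,16S) 4-nitrobenzoate F4, and mild methanolysis (K2CO3, MeOH, 0 °C) releases 24.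

**Further compounds**

F1 | step 3 | methyl (1R,2R,3R)-2-(1,3-dioxolan-2-yl)-1,3-dimethylcyclohex-4-ene-1-carboxylate | COC(=O)[C@]1(C)CC=C[C@@H](C)[C@H]1C1OCCO1
F2 | step 3 | methyl (1R,2R)-2-(1,3-dioxolan-2-yl)-1,3-dimethylcyclohex-3-ene-1-carboxylate | COC(=O)[C@]1(C)CCC=C(C)[C@H]1C1OCCO1
F3 | step 13 | (15R,16S) diastereomer of 24 | COC(=O)[C@]1(C)CCC[C@@]2(C)[C@H]1[C@@H](O)C[C@@](C)(O)[C@@H]2CC/C(C)=C/[C@@H](O)[C@H]1OC(=O)C=C1C
F4 | step 13 | 15-O-(4-nitrobenzoyl) ester of 24 | COC(=O)[C@]1(C)CCC[C@@]2(C)[C@H]1[C@@H](O)C[C@@](C)(O)[C@@H]2CC/C(C)=C/[C@H](OC(=O)c1ccc(cc1)[N+](=O)[O-])[C@H]1OC(=O)C=C1C
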